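**Strategy.** Ring B of the bicycle (C1–C4, C4a, C8a, carrying the exocyclic alkene at C2) is read as a Birch-reduced aryl ether: its tetrasubstituted C4a=C8a alkene and C2 form the 1,4-diene of a 6-alkoxytetralin. Ring A is therefore annulated onto a m-methoxybenzyl unit in one flask: copper-catalysed coupling of 3-methoxybenzylmagnesium chloride with prenyl bromide forms C7–C8, and acid then closes the tertiary cation onto the ring carbon para to oxygen, forming C4a–C5. Birch reduction gives a regiodefined enol triflate; its vinyllithium adds to a stereodefined 1,2-dioxane aldehyde, and a reductive allylic transposition sets the Z alkene.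

Key step: step 1

Remark on locants: the bicycle is numbered as the octahydronaphthalene of the target (C2 exocyclic alkene carbon, C5 gem-dimethyl carbon, ring A = C4a, C5–C8, C8a); in the dioxane, C3 carries the propanoate side chain and C6 the methyl group. CIP descriptors at C6 change along the route only because substituent priorities change.

Step 1
Reactants: 1 3-methoxybenzylmagnesium chloride; 2 prenyl bromide (1-bromo-3-methylbut-2-ene)
Product: 4 6-methoxy-1,1-dimethyl-1,2,3,4-tetrahydronaphthalene, via arylalkene 3 (not isolated)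
Conditions: Li2CuCl4 (3 mol %), THF, 0 °C → rt; then THF replaced by CH2Cl2, MeSO3H, 0 °C → rt (one flask)
Reagents that add atoms: none
Why: Copper-catalysed Grignard–allyl halide coupling at the primary carbon of the bromide (the classical benzyl Grignard/prenyl halide coupling) forms the C7–C8 bond and gives 3; MeSO3H then protonates the trisubstituted alkene to the tertiary cation, which alkylates the arene (Friedel–Crafts cycloalkylation, the textbook route from 5-aryl-2-methylpent-2-enes to 1,1-dimethyltetralins) and forms the C4a–C5 bond with its quaternary carbon. Ring A closes as a six-membered ring in a 6-endo cation–arene closure, the attacked aromatic C=C lying inside the new ring; a five-membered closure is not possible because the cation sits four atoms from the ring. No stereocentre is formed. The step needs regioselectivity between the two ring positions ortho to the benzylic carbon: the one para to OMe is activated and unhindered, whereas the one between the two substituents is ortho to OMe and would put OMe peri to the gem-dimethyl group. Coupling at the tertiary allyl terminus is disfavoured by the copper catalyst and by the bulk of that carbon.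

Step 2
Reactants: 4 6-methoxy-1,1-dimethyl-1,2,3,4-tetrahydronaphthalene
Product: 5 5,5-dimethyl-5,6,7,8-tetrahydronaphthalen-2-ol
Conditions: BBr3, CH2Cl2, −78 → 0 °C; then H2O
Reagents that add atoms: none
Why: Lewis-acid cleavage of the aryl methyl ether via the aryloxydibromoborane; the benzylic quaternary carbon has no leaving group and should survive.

Step 3
Reactants: 5 5,5-dimethyl-5,6,7,8-tetrahydronaphthalen-2-ol
Product: 6 tert-butyl[(5,5-dimethyl-5,6,7,8-tetrahydronaphthalen-2-yl)oxy]dimethylsilane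
Conditions: imidazole, DMF, rt
Reagents that add atoms: tert-butyldimethylsilyl chloride, CC(C)(C)[Si](C)(C)Cl
Why: Standard O-silylation of a phenol; the silyl group is needed so that the Birch product is a silyl enol ether that can be turned into a regiodefined enolate.

Step 4
Reactants: 6 tert-butyl[(5,5-dimethyl-5,6,7,8-tetrahydronaphthalen-2-yl)oxy]dimethylsilane
Product: 7 tert-butyl[(5,5-dimethyl-1,4,5,6,7,8-hexahydronaphthalen-2-yl)oxy]dimethylsilane
Conditions: Li, liquid NH3, THF, t-BuOH, −78 → −33 °C; then MeOH, pH 7 buffer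
Reagents that add atoms: none
Why: Birch reduction of an aryl silyl ether: oxygen and alkyl substituents stay on sp2 carbons, so protonation falls on C1 and C4, giving the 1,4-diene with the tetrasubstituted C4a=C8a alkene and the enol ether double bond fixed at C2=C3.

Step 5
Reactants: 7 tert-butyl[(5,5-dimethyl-1,4,5,6,7,8-hexahydronaphthalen-2-yl)oxy]dimethylsilane
Product: 9 5,5-dimethyl-1,4,5,6,7,8-hexahydronaphthalen-2-yl trifluoromethanesulfonate, via lithium enolate 8 (not isolated)
Conditions: MeLi, THF, 0 °C → rt; then PhNTf2, −78 → 0 °C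
Reagents that add atoms: N-phenylbis(trifluoromethanesulfonimide), O=S(=O)(N(c1ccccc1)S(=O)(=O)C(F)(F)F)C(F)(F)F
Why: Regiospecific enolate generation by Si–O cleavage of a silyl enol ether (no proton source, so no equilibration to the conjugated dienolate), followed by O-triflation.

Step 6
Reactants: 9 5,5-dimethyl-1,4,5,6,7,8-hexahydronaphthalen-2-yl trifluoromethanesulfonate
Product: 10 (5,5-dimethyl-1,4,5,6,7,8-hexahydronaphthalen-2-yl)trimethylstannane
Conditions: Pd(PPh3)4 (5 mol %), LiCl, THF, 60 °C
Reagents that add atoms: hexamethylditin, C[Sn](C)(C)[Sn](C)(C)C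
Why: Palladium-catalysed stannylation of an enol triflate (oxidative addition, Sn–Sn transmetalation, reductive elimination) with retention of the alkene position.

Step 7
Reactants: 11 geraniol
Product: 12 (2S,3S)-2,3-epoxygeraniol
Conditions: Ti(OiPr)4 (5 mol %), L-(+)-diethyl tartrate (6 mol %), t-BuOOH, 4 Å molecular sieves, CH2Cl2, −20 °C
Reagents that add atoms: tert-butyl hydroperoxide, CC(C)(C)OO
Why: Sharpless asymmetric epoxidation of the allylic alcohol; the L-tartrate complex delivers oxygen to the face that gives the (2S,3S)-epoxide and leaves the remote alkene untouched.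

Step 8
Reactants: 12 (2S,3S)-2,3-epoxygeraniol
Product: 13 (3S)-3,7-dimethyloct-6-ene-1,3-diol
Conditions: NaAlH2(OCH2CH2OCH3)2, THF, 0 °C → rt; aq. Rochelle salt
Reagents that add atoms: none
Why: Alkoxide-directed intramolecular hydride delivery to C2 of the 2,3-epoxy alcohol gives the 1,3-diol; the tertiary C–O bond is untouched, so C3 keeps its configuration.

Step 9
Reactants: 13 (3S)-3,7-dimethyloct-6-ene-1,3-diol
Product: 15 (2S)-2-methyl-2-(4-methylpent-3-en-1-yl)oxetane, via monotosylate 14 (not isolated)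
Conditions: n-BuLi (1.0 equiv), THF, 0 °C; TsCl (1.0 equiv); then n-BuLi (1.05 equiv), 0 → 60 °C
Reagents that add atoms: none
Why: Selective sulfonylation of the primary alkoxide and 4-exo-tet Williamson closure by the tertiary alkoxide; the stereocentre is the nucleophile and is retained.

Step 10
Reactants: 15 (2S)-2-methyl-2-(4-methylpent-3-en-1-yl)oxetane
Product: 16 3-[(2S)-2-methyloxetan-2-yl]propanal
Conditions: O3, CH2Cl2, −78 °C; then Me2S, −78 °C → rt
Reagents that add atoms: ozone, [O-][O+]=O
Why: Ozonolysis of the only alkene with reductive work-up; the oxetane is inert.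

Step 11
Reactants: 16 3-[(2S)-2-methyloxetan-2-yl]propanal; 17 (E)-crotylboronic acid pinacol ester
Product: 18 (3R,4S)-3-methyl-6-[(2S)-2-methyloxetan-2-yl]hex-1-en-4-ol
Conditions: (R)-3,3'-bis(2,4,6-triisopropylphenyl)-1,1'-binaphthyl-2,2'-diyl hydrogen phosphate (5 mol %), toluene, 4 Å molecular sieves, −30 °C; aq. NaHCO3
Reagents that add atoms: none
Why: Chiral phosphoric acid-catalysed crotylboration through a closed chair transition state: the E-crotyl geometry sets the anti relationship and the (R)-acid (which gives the R alcohol from benzaldehyde) directs Re-face attack, setting the carbinol as S; the minor facial isomer is a diastereomer and should be removable by chromatography at 21.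

Step 12
Reactants: 18 (3R,4S)-3-methyl-6-[(2S)-2-methyloxetan-2-yl]hex-1-en-4-ol
Product: 19 (3R,4S)-3-methyl-6-[(2S)-2-methyloxetan-2-yl]hex-1-en-4-yl methanesulfonate
Conditions: Et3N, CH2Cl2, 0 °C
Reagents that add atoms: methanesulfonyl chloride, CS(=O)(=O)Cl
Why: Sulfonylation with retention; it must come before oxetane opening, since the free secondary hydroxyl would otherwise open the activated oxetane to a tetrahydrofuran.

Step 13
Reactants: 19 (3R,4S)-3-methyl-6-[(2S)-2-methyloxetan-2-yl]hex-1-en-4-yl methanesulfonate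
Product: 20 (3R,4S,7R)-7-hydroperoxy-9-hydroxy-3,7-dimethylnon-1-en-4-yl methanesulfonate
Conditions: anhydrous H2O2 in Et2O (excess), Me3SiOTf (20 mol %), −78 → 0 °C
Reagents that add atoms: hydrogen peroxide, OO
Why: Lewis acid-mediated perhydrolysis of a 2,2-disubstituted oxetane: H2O2 attacks the activated tertiary carbon from the side opposite the leaving oxygen (inversion), giving the tertiary hydroperoxide and the primary alcohol.

Step 14
Reactants: 20 (3R,4S,7R)-7-hydroperoxy-9-hydroxy-3,7-dimethylnon-1-en-4-yl methanesulfonate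
Product: 21 2-[(3R,6R)-6-[(2R)-but-3-en-2-yl]-3-methyl-1,2-dioxan-3-yl]ethan-1-ol
Conditions: KOtBu (1.05 equiv), 18-crown-6, THF, 0 °C → rt
Reagents that add atoms: none
Why: The peroxide anion (far more acidic than the alcohol) displaces the secondary mesylate in a 6-exo-tet SN2 reaction with inversion, closing the 1,2-dioxane and setting the ring CH–O centre; the vinyl group is a base-stable masked carboxyl, so no elimination through an enolate can occur.

Step 15
Reactants: 21 2-[(3R,6R)-6-[(2R)-but-3-en-2-yl]-3-methyl-1,2-dioxan-3-yl]ethan-1-ol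
Product: 22 (2S)-2-[(3R,6R)-6-(2-hydroxyethyl)-6-methyl-1,2-dioxan-3-yl]propanal
Conditions: O3, CH2Cl2, −78 °C; then Me2S; used at once
Reagents that add atoms: ozone, [O-][O+]=O
Why: Ozonolysis of the terminal vinyl group; dialkyl peroxides are inert to ozone and to Me2S.

Step 16
Reactants: 22 (2S)-2-[(3R,6R)-6-(2-hydroxyethyl)-6-methyl-1,2-dioxan-3-yl]propanal
Product: 24 methyl (2S)-2-[(3R,6R)-6-(2-hydroxyethyl)-6-methyl-1,2-dioxan-3-yl]propanoate, via carboxylic acid 23 (not isolated)
Conditions: NaClO2, NaH2PO4, 2-methylbut-2-ene, t-BuOH/H2O, 0 °C → rt; then Me3SiCHN2, toluene/MeOH, 0 °C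
Reagents that add atoms: sodium chlorite, [Na+].[O-]Cl=O; trimethylsilyldiazomethane, C[Si](C)(C)C=[N+]=[N-]
Why: Pinnick oxidation at weakly acidic pH (no epimerisation at C2, primary alcohol untouched), then methylation of the acid by the diazoalkane.

Step 17
Reactants: 24 methyl (2S)-2-[(3R,6R)-6-(2-hydroxyethyl)-6-methyl-1,2-dioxan-3-yl]propanoate
Product: 25 methyl (2S)-2-[(3R,6R)-6-methyl-6-(2-oxoethyl)-1,2-dioxan-3-yl]propanoate
Conditions: Dess–Martin periodinane, NaHCO3, CH2Cl2, 0 °C → rt; used at once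
Reagents that add atoms: none
Why: Neutral hypervalent iodine oxidation of the primary alcohol; no base is present that could eliminate the beta-peroxy aldehyde.

Step 18
Reactants: 25 methyl (2S)-2-[(3R,6R)-6-methyl-6-(2-oxoethyl)-1,2-dioxan-3-yl]propanoate
Product: 26 methyl (2S)-2-[(3R,6R)-6-(3-methoxyprop-2-en-1-yl)-6-methyl-1,2-dioxan-3-yl]propanoate (E/Z mixture)
Conditions: KN(SiMe3)2, THF, −78 °C (ylide formation); then 25 added, −78 → 0 °C
Reagents that add atoms: (methoxymethyl)triphenylphosphonium chloride, [Cl-].COC[P+](c1ccccc1)(c1ccccc1)c1ccccc1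
Why: Wittig methoxymethylenation; addition of the ylide to the unhindered aldehyde at −78 °C should be faster than enolisation, as it is for beta-silyloxy aldehydes.

Step 19
Reactants: 26 methyl (2S)-2-[(3R,6R)-6-(3-methoxyprop-2-en-1-yl)-6-methyl-1,2-dioxan-3-yl]propanoate
Product: 27 methyl (2S)-2-[(3R,6R)-6-methyl-6-(3-oxopropyl)-1,2-dioxan-3-yl]propanoate
Conditions: 0.5 M aq. HCl, THF, rt
Reagents that add atoms: water, O
Why: Acid hydrolysis of the enol ether completes the one-carbon homologation; in this aldehyde the peroxide is gamma to the carbonyl, so it cannot be eliminated.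

Step 20
Reactants: 10 (5,5-dimethyl-1,4,5,6,7,8-hexahydronaphthalen-2-yl)trimethylstannane; 27 methyl (2S)-2-[(3R,6R)-6-methyl-6-(3-oxopropyl)-1,2-dioxan-3-yl]propanoate
Product: 29 methyl (2S)-2-[(3R,6S)-6-[3-(5,5-dimethyl-1,4,5,6,7,8-hexahydronaphthalen-2-yl)-3-hydroxypropyl]-6-methyl-1,2-dioxan-3-yl]propanoate (both carbinol epimers), via vinyllithium 28 (not isolated)
Conditions: MeLi, THF, −78 °C; then 27, −78 °C; aq. NH4Cl
Reagents that add atoms: none
Why: Tin–lithium exchange gives the vinyllithium with the C2=C3 bond in place, and its 1,2-addition to the aldehyde at −78 °C should be much faster than attack on the ester or the O–O bond; the carbinol configuration is irrelevant because the next step destroys it.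

Step 21
Reactants: 29 methyl (2S)-2-[(3R,6S)-6-[3-(5,5-dimethyl-1,4,5,6,7,8-hexahydronaphthalen-2-yl)-3-hydroxypropyl]-6-methyl-1,2-dioxan-3-yl]propanoate
Product: 32 methyl (2S)-2-[(3R,6S)-6-[(3Z)-3-(5,5-dimethyl-3,4,5,6,7,8-hexahydronaphthalen-2(1H)-ylidene)propyl]-6-methyl-1,2-dioxan-3-yl]propanoate, via sulfonylhydrazine adduct 30 (not isolated), via allylic diazene 31 (not isolated)
Conditions: 2-nitrobenzenesulfonylhydrazide, PPh3, diethyl azodicarboxylate, THF, −30 °C; then 23 °C
Reagents that add atoms: none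
Why: Reductive 1,3-transposition of an allylic alcohol: Mitsunobu displacement, loss of sulfinic acid to the monoalkyl diazene and retro-ene loss of N2 deliver hydrogen to C3 and move the alkene to the exocyclic position; in the six-membered transition state the side chain sits pseudo-equatorial and so ends trans to C3 and cis to C1 (Z) from either carbinol epimer.

Step 22
Reactants: 32 methyl (2S)-2-[(3R,6S)-6-[(3Z)-3-(5,5-dimethyl-3,4,5,6,7,8-hexahydronaphthalen-2(1H)-ylidene)propyl]-6-methyl-1,2-dioxan-3-yl]propanoate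
Product: 33 (2S)-2-[(3R,6S)-6-[(3Z)-3-(5,5-dimethyl-3,4,5,6,7,8-hexahydronaphthalen-2(1H)-ylidene)propyl]-6-methyl-1,2-dioxan-3-yl]propanoic acid
Conditions: LiOH, THF/MeOH/H2O, 0 °C → rt; then dilute HCl to pH 4
Reagents that add atoms: lithium hydroxide, [Li+].[OH-]
Why: Mild saponification of the methyl ester, as is usual for 1,2-dioxane-3-alkanoate esters; the skipped diene and the peroxide should tolerate cold aqueous base.

**Compound list**

1 | 3-methoxybenzylmagnesium chloride | COc1cccc(C[Mg]Cl)c1 | starting material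
2 | prenyl bromide (1-bromo-3-methylbut-2-ene) | CC(C)=CCBr | starting material
3 | 1-methoxy-3-(4-methylpent-3-en-1-yl)benzene | COc1cccc(CCC=C(C)C)c1 | intermediate
4 | 6-methoxy-1,1-dimethyl-1,2,3,4-tetrahydronaphthalene | COc1ccc2c(c1)CCCC2(C)C | intermediate
5 | 5,5-dimethyl-5,6,7,8-tetrahydronaphthalen-2-ol | Oc1ccc2c(c1)CCCC2(C)C | intermediate
6 | tert-butyl[(5,5-dimethyl-5,6,7,8-tetrahydronaphthalen-2-yl)oxy]dimethylsilane | CC(C)(C)[Si](C)(C)Oc1ccc2c(c1)CCCC2(C)C | intermediate
7 | tert-butyl[(5,5-dimethyl-1,4,5,6,7,8-hexahydronaphthalen-2-yl)oxy]dimethylsilane | CC(C)(C)[Si](C)(C)OC1=CCC2=C(C1)CCCC2(C)C | intermediate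
8 | lithium 5,5-dimethyl-1,4,5,6,7,8-hexahydronaphthalen-2-olate | [Li]OC1=CCC2=C(C1)CCCC2(C)C | intermediate
9 | 5,5-dimethyl-1,4,5,6,7,8-hexahydronaphthalen-2-yl trifluoromethanesulfonate | O=S(=O)(OC1=CCC2=C(C1)CCCC2(C)C)C(F)(F)F | intermediate
10 | (5,5-dimethyl-1,4,5,6,7,8-hexahydronaphthalen-2-yl)trimethylstannane | C[Sn](C)(C)C1=CCC2=C(C1)CCCC2(C)C | intermediate
11 | geraniol | CC(C)=CCC/C(C)=C/CO | starting material
12 | (2S,3S)-2,3-epoxygeraniol | CC(C)=CCC[C@]1(C)O[C@H]1CO | intermediate
13 | (3S)-3,7-dimethyloct-6-ene-1,3-diol | CC(C)=CCC[C@](C)(O)CCO | intermediate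
14 | (3S)-3-hydroxy-3,7-dimethyloct-6-en-1-yl 4-methylbenzenesulfonate | CC(C)=CCC[C@](C)(O)CCOS(=O)(=O)c1ccc(C)cc1 | intermediate
15 | (2S)-2-methyl-2-(4-methylpent-3-en-1-yl)oxetane | CC(C)=CCC[C@@]1(C)CCO1 | intermediate
16 | 3-[(2S)-2-methyloxetan-2-yl]propanal | O=CCC[C@@]1(C)CCO1 | intermediate
17 | (E)-crotylboronic acid pinacol ester | C/C=C/CB1OC(C)(C)C(C)(C)O1 | starting material
18 | (3R,4S)-3-methyl-6-[(2S)-2-methyloxetan-2-yl]hex-1-en-4-ol | C[C@H](C=C)[C@@H](O)CC[C@@]1(C)CCO1 | intermediate
19 | (3R,4S)-3-methyl-6-[(2S)-2-methyloxetan-2-yl]hex-1-en-4-yl methanesulfonate | C[C@H](C=C)[C@@H](OS(C)(=O)=O)CC[C@@]1(C)CCO1 | intermediate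
20 | (3R,4S,7R)-7-hydroperoxy-9-hydroxy-3,7-dimethylnon-1-en-4-yl methanesulfonate | C[C@H](C=C)[C@@H](OS(C)(=O)=O)CC[C@](C)(CCO)OO | intermediate
21 | 2-[(3R,6R)-6-[(2R)-but-3-en-2-yl]-3-methyl-1,2-dioxan-3-yl]ethan-1-ol | C[C@H](C=C)[C@H]1CC[C@](C)(CCO)OO1 | intermediate
22 | (2S)-2-[(3R,6R)-6-(2-hydroxyethyl)-6-methyl-1,2-dioxan-3-yl]propanal | C[C@H](C=O)[C@H]1CC[C@](C)(CCO)OO1 | intermediate
23 | (2S)-2-[(3R,6R)-6-(2-hydroxyethyl)-6-methyl-1,2-dioxan-3-yl]propanoic acid | C[C@H](C(=O)O)[C@H]1CC[C@](C)(CCO)OO1 | intermediate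
24 | methyl (2S)-2-[(3R,6R)-6-(2-hydroxyethyl)-6-methyl-1,2-dioxan-3-yl]propanoate | C[C@H](C(=O)OC)[C@H]1CC[C@](C)(CCO)OO1 | intermediate
25 | methyl (2S)-2-[(3R,6R)-6-methyl-6-(2-oxoethyl)-1,2-dioxan-3-yl]propanoate | C[C@H](C(=O)OC)[C@H]1CC[C@](C)(CC=O)OO1 | intermediate
26 | methyl (2S)-2-[(3R,6R)-6-(3-methoxyprop-2-en-1-yl)-6-methyl-1,2-dioxan-3-yl]propanoate (E/Z mixture) | C[C@H](C(=O)OC)[C@H]1CC[C@](C)(CC=COC)OO1 | intermediate
27 | methyl (2S)-2-[(3R,6R)-6-methyl-6-(3-oxopropyl)-1,2-dioxan-3-yl]propanoate | C[C@H](C(=O)OC)[C@H]1CC[C@](C)(CCC=O)OO1 | intermediate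
28 | (5,5-dimethyl-1,4,5,6,7,8-hexahydronaphthalen-2-yl)lithium | [Li]C1=CCC2=C(C1)CCCC2(C)C | intermediate
29 | methyl (2S)-2-[(3R,6S)-6-[3-(5,5-dimethyl-1,4,5,6,7,8-hexahydronaphthalen-2-yl)-3-hydroxypropyl]-6-methyl-1,2-dioxan-3-yl]propanoate (carbinol epimers) | C[C@H](C(=O)OC)[C@H]1CC[C@](C)(CCC(O)C2=CCC3=C(C2)CCCC3(C)C)OO1 | intermediate
30 | methyl (2S)-2-[(3R,6S)-6-[3-(5,5-dimethyl-1,4,5,6,7,8-hexahydronaphthalen-2-yl)-3-[1-(2-nitrobenzenesulfonyl)hydrazin-1-yl]propyl]-6-methyl-1,2-dioxan-3-yl]propanoate | C[C@H](C(=O)OC)[C@H]1CC[C@](C)(CCC(N(N)S(=O)(=O)c4ccccc4[N+](=O)[O-])C2=CCC3=C(C2)CCCC3(C)C)OO1 | intermediate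
31 | methyl (2S)-2-[(3R,6S)-6-[3-diazenyl-3-(5,5-dimethyl-1,4,5,6,7,8-hexahydronaphthalen-2-yl)propyl]-6-methyl-1,2-dioxan-3-yl]propanoate | C[C@H](C(=O)OC)[C@H]1CC[C@](C)(CCC(N=N)C2=CCC3=C(C2)CCCC3(C)C)OO1 | intermediate
32 | methyl (2S)-2-[(3R,6S)-6-[(3Z)-3-(5,5-dimethyl-3,4,5,6,7,8-hexahydronaphthalen-2(1H)-ylidene)propyl]-6-methyl-1,2-dioxan-3-yl]propanoate | C[C@H](C(=O)OC)[C@H]1CC[C@](C)(CC/C=C2/CCC3=C(CCCC3(C)C)C2)OO1 | intermediate
33 | (2S)-2-[(3R,6S)-6-[(3Z)-3-(5,5-dimethyl-3,4,5,6,7,8-hexahydronaphthalen-2(1H)-ylidene)propyl]-6-methyl-1,2-dioxan-3-yl]propanoic acid | C[C@H](C(=O)O)[C@H]1CC[C@](C)(CC/C=C2/CCC3=C(CCCC3(C)C)C2)OO1 | target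

**Step count.** Total: 22 steps. Longest linear sequence: 16 steps (steps 7–19 from geraniol, then steps 20–22).

**Steps most likely to fail**

1. Step 21. The Mitsunobu displacement at the hindered dienyl carbinol may be slow, so that triphenylphosphine attacks the O–O bond or the azodicarboxylate dehydrogenates the cyclohexa-1,4-diene ring before the diazene forms. The fallback sets out from 29 and comes back at 32. Oxidation of 29 with Dess–Martin periodinane should give the dienyl ketone F1, and condensation with 4-methylbenzenesulfonylhydrazide the tosylhydrazone F2. Reduction of F2 with catecholborane at 0 °C and warming with NaOAc·3H2O should expel sulfinate and give the same allylic diazene 31, which collapses to 32 without phosphine or azodicarboxylate.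

2. Step 14. Base-induced E2 loss of the secondary mesylate, towards the diene conjugated with the vinyl group, may outrun the 6-exo-tet attack of the tertiary peroxide anion. The fallback sets out from 16 and comes back at 24. Horner–Wadsworth–Emmons olefination of 16 with methyl 2-(diethoxyphosphoryl)propanoate (NaH, THF) should give the E-enoate F3. Opening the oxetane with H2O2 and Me3SiOTf as in step 13 should give the hydroperoxy enoate F4. Et2NH in CF3CH2OH should then bring about the 6-exo-trig conjugate addition of the hydroperoxide to the enoate. The C2/C3 diastereomers of the resulting dioxane would have to be separated by chromatography to obtain 24, so steps 11–16 are bypassed at the cost of stereocontrol.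

3. Step 4. The aryl O–Si bond may be cleaved by lithium amide or alkoxide during the reduction, and the silyl dienol ether may be lost or isomerised into conjugation on work-up. The fallback sets out from 4 and comes back at 9. Birch reduction of the methyl ether 4 (Li, NH3, t-BuOH) should give the methyl enol ether F5. N-Bromosuccinimide in wet THF at 0 °C should brominate the enol ether carbon C3 and give the bromo ketone F6. Reductive silylation with Zn and Me3SiCl should give the regiodefined trimethylsilyl enol ether F7, which is taken to 9 with MeLi and PhNTf2 as in step 5 (via 8).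

Further compounds
F1 | step 21 | methyl (2S)-2-[(3R,6R)-6-[3-(5,5-dimethyl-1,4,5,6,7,8-hexahydronaphthalen-2-yl)-3-oxopropyl]-6-methyl-1,2-dioxan-3-yl]propanoate | C[C@H](C(=O)OC)[C@H]1CC[C@](C)(CCC(=O)C2=CCC3=C(C2)CCCC3(C)C)OO1
F2 | step 21 | methyl (2S)-2-[(3R,6S)-6-[3-(5,5-dimethyl-1,4,5,6,7,8-hexahydronaphthalen-2-yl)-3-[2-(4-methylbenzenesulfonyl)hydrazinylidene]propyl]-6-methyl-1,2-dioxan-3-yl]propanoate | C[C@H](C(=O)OC)[C@H]1CC[C@](C)(CCC(=NNS(=O)(=O)c4ccc(C)cc4)C2=CCC3=C(C2)CCCC3(C)C)OO1
F3 | step 14 | methyl (2E)-2-methyl-5-[(2S)-2-methyloxetan-2-yl]pent-2-enoate | COC(=O)/C(C)=C/CC[C@@]1(C)CCO1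
F4 | step 14 | methyl (2E,6R)-6-hydroperoxy-8-hydroxy-2,6-dimethyloct-2-enoate | COC(=O)/C(C)=C/CC[C@](C)(CCO)OO
F5 | step 4 | 2-methoxy-5,5-dimethyl-1,4,5,6,7,8-hexahydronaphthalene | COC1=CCC2=C(C1)CCCC2(C)C
F6 | step 4 | 3-bromo-5,5-dimethyl-3,4,5,6,7,8-hexahydronaphthalen-2(1H)-one (racemic) | O=C1CC2=C(CC1Br)C(C)(C)CCC2
F7 | step 4 | trimethyl[(5,5-dimethyl-1,4,5,6,7,8-hexahydronaphthalen-2-yl)oxy]silane | C[Si](C)(C)OC1=CCC2=C(C1)CCCC2(C)C
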